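**Plan**

1. Cuts: the acid goes back to its methyl ester. The cyclohexene ring (C3a–C4–C5–C6=C7–C7a, indene numbering) is a Diels–Alder retron: its C6=C7 alkene lies opposite the ester-bearing C3a–C4 edge, so C4–C5 and C3a–C7a are cut, with the cyclopentene carbons C3=C2–C1 as a three-atom tether. This unfolds both rings into a linear (2E,4Z,7E,9E,11E,13E)-hexaenoate.
2. In that hexaene the quaternary C5 is a diene terminus and its bond to the dienyl arm is an sp2–sp2 single bond; it is cut last into a tetraenoate vinyl iodide and a phenyldienyl stannane.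
3. Forward: the iodide is built linearly from methyl (R)-3-hydroxy-2-methylpropanoate (Wittig, Corey–Fuchs/methylation, hydrozirconation–iodination on one side; Still–Gennari, reduction, oxidation–Wittig on the other). The stannane comes from (E)-4-phenylbut-3-en-2-one by enyne carboalumination.
4. Stille coupling completes the tetraene and the intramolecular Diels–Alder reaction follows in the same flask, closing the six- and five-membered rings together; thiolate demethylation ends the route.
5. Stereochemistry: C1 is bought with the hydroxy ester. C3a, C4, C5 and C7a are all set in the cycloaddition by alkene geometry, an ester-endo transition state (trans ring fusion) and 1,3-allylic strain between C1–H and the C7 methyl (face selection).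

Key step: step 15

Remark: iodide 15 is assumed not to undergo its own cycloaddition at 23 °C, because its diene carries iodine and lacks the extended conjugation of hexaene 24.

**Route**

Step 1
Reactants: 1 methyl (R)-3-hydroxy-2-methylpropanoate
Product: 2 methyl (R)-3-[(tert-butyldimethylsilyl)oxy]-2-methylpropanoate
Conditions: TBSCl, imidazole, CH2Cl2, 0 → 23 °C
Reagents that add atoms: tert-butyldimethylsilyl chloride, CC(C)(C)[Si](C)(C)Cl
Why: Imidazole-promoted silylation of the primary alcohol, which does not touch the stereocentre.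

Step 2
Reactants: 2 methyl (R)-3-[(tert-butyldimethylsilyl)oxy]-2-methylpropanoate
Product: 3 (R)-3-[(tert-butyldimethylsilyl)oxy]-2-methylpropanal
Conditions: i-Bu2AlH, CH2Cl2, −78 °C
Reagents that add atoms: none
Why: Partial ester reduction at −78 °C stops at the aluminium hemiacetal and releases the aldehyde on work-up; the α-stereocentre should be kept by using the crude aldehyde at once.

Step 3
Reactants: 3 (R)-3-[(tert-butyldimethylsilyl)oxy]-2-methylpropanal
Product: 4 (2E,4S)-5-[(tert-butyldimethylsilyl)oxy]-2,4-dimethylpent-2-enal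
Conditions: Ph3P=C(Me)CHO, toluene, 80 °C
Reagents that add atoms: 2-(triphenylphosphoranylidene)propanal, CC(C=O)=P(c1ccccc1)(c1ccccc1)c1ccccc1
Why: Wittig olefination with a stabilized, non-basic ylide should give the E-trisubstituted enal without enolizing 3.

Step 4
Reactants: 4 (2E,4S)-5-[(tert-butyldimethylsilyl)oxy]-2,4-dimethylpent-2-enal
Product: 5 tert-butyl{[(2S,3E)-6,6-dibromo-2,4-dimethylhexa-3,5-dien-1-yl]oxy}dimethylsilane
Conditions: CBr4, PPh3, CH2Cl2, 0 °C
Reagents that add atoms: carbon tetrabromide, BrC(Br)(Br)Br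
Why: Corey–Fuchs (Ramirez) dibromo-olefination of the aldehyde by the ylide Ph3P=CBr2 formed in the flask.

Step 5
Reactants: 5 tert-butyl{[(2S,3E)-6,6-dibromo-2,4-dimethylhexa-3,5-dien-1-yl]oxy}dimethylsilane
Product: 7 tert-butyl{[(2S,3E)-2,4-dimethylhept-3-en-5-yn-1-yl]oxy}dimethylsilane, via lithium acetylide 6 (not isolated)
Conditions: n-BuLi (2.2 equiv), THF, −78 °C; then MeI, −78 → 23 °C
Reagents that add atoms: iodomethane, CI
Why: Second stage of the Corey–Fuchs reaction: bromine–lithium exchange and Fritsch–Buttenberg–Wiechell rearrangement give the lithium acetylide, which is methylated on carbon.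

Step 6
Reactants: 7 tert-butyl{[(2S,3E)-2,4-dimethylhept-3-en-5-yn-1-yl]oxy}dimethylsilane
Product: 9 tert-butyl{[(2S,3E,5E)-6-iodo-2,4-dimethylhepta-3,5-dien-1-yl]oxy}dimethylsilane, via alkenylzirconocene 8 (not isolated)
Conditions: Cp2Zr(H)Cl (2 equiv), THF, 23 → 50 °C; then I2, 0 °C
Reagents that add atoms: iodine, II
Why: Hydrozirconation adds Zr–H syn to the alkyne only, with zirconium expected at the less hindered methyl-bearing carbon after equilibration by excess reagent (as with 1-arylpropynes); iodinolysis with retention should give the 5E iodide.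

Step 7
Reactants: 9 tert-butyl{[(2S,3E,5E)-6-iodo-2,4-dimethylhepta-3,5-dien-1-yl]oxy}dimethylsilane
Product: 10 (2S,3E,5E)-6-iodo-2,4-dimethylhepta-3,5-dien-1-ol
Conditions: Bu4NF, THF, 0 °C
Reagents that add atoms: none
Why: Fluoride cleaves the primary silyl ether while the vinyl iodide is inert.

Step 8
Reactants: 10 (2S,3E,5E)-6-iodo-2,4-dimethylhepta-3,5-dien-1-ol
Product: 11 (2S,3E,5E)-6-iodo-2,4-dimethylhepta-3,5-dienal
Conditions: Dess–Martin periodinane, pyridine, CH2Cl2, 0 °C
Reagents that add atoms: none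
Why: Dess–Martin oxidation under buffered, non-enolizing conditions should keep the α-stereocentre of this β,γ-unsaturated aldehyde, which is used crude.

Step 9
Reactants: 11 (2S,3E,5E)-6-iodo-2,4-dimethylhepta-3,5-dienal
Product: 12 methyl (2Z,4S,5E,7E)-8-iodo-2,4,6-trimethylnona-2,5,7-trienoate
Conditions: (CF3CH2O)2P(O)CH(Me)CO2Me, KN(SiMe3)2, 18-crown-6, THF, −78 °C
Reagents that add atoms: methyl 2-[bis(2,2,2-trifluoroethoxy)phosphoryl]propanoate, COC(=O)C(C)P(=O)(OCC(F)(F)F)OCC(F)(F)F
Why: Still–Gennari olefination: the electron-poor phosphonate under dissociating conditions eliminates kinetically to the Z-enoate, and −78 °C should limit enolization of 11.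

Step 10
Reactants: 12 methyl (2Z,4S,5E,7E)-8-iodo-2,4,6-trimethylnona-2,5,7-trienoate
Product: 13 (2Z,4S,5E,7E)-8-iodo-2,4,6-trimethylnona-2,5,7-trien-1-ol
Conditions: i-Bu2AlH, CH2Cl2, −78 °C
Reagents that add atoms: none
Why: 1,2-Reduction of the enoate to the Z-allylic alcohol, with the vinyl iodide tolerated.

Step 11
Reactants: 13 (2Z,4S,5E,7E)-8-iodo-2,4,6-trimethylnona-2,5,7-trien-1-ol
Product: 15 methyl (2E,4Z,6R,7E,9E)-10-iodo-2,4,6,8-tetramethylundeca-2,4,7,9-tetraenoate, via Z-enal 14 (not isolated)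
Conditions: MnO2, Ph3P=C(Me)CO2Me, CH2Cl2, 23 → 40 °C
Reagents that add atoms: methyl 2-(triphenylphosphoranylidene)propanoate, COC(=O)C(C)=P(c1ccccc1)(c1ccccc1)c1ccccc1
Why: Allylic oxidation by MnO2 with in situ Wittig olefination by the stabilized ylide should give the 2E alkene and avoid isolating the isomerization-prone Z-enal.

Step 12
Reactants: 16 (E)-4-phenylbut-3-en-2-one
Product: 19 [(1E)-but-1-en-3-yn-1-yl]benzene, via enol phosphate 17 (not isolated), via lithium acetylide 18 (not isolated)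
Conditions: LiN(i-Pr)2, THF, −78 °C; ClP(O)(OEt)2, −78 → 23 °C; then LiN(i-Pr)2 (2.3 equiv), −78 → 23 °C
Reagents that add atoms: none
Why: O-Phosphorylation of the kinetic methyl-ketone enolate and base-induced elimination of the enol phosphate convert the methyl ketone into the terminal alkyne.

Step 13
Reactants: 19 [(1E)-but-1-en-3-yn-1-yl]benzene
Product: 21 [(1E,3E)-4-iodo-3-methylbuta-1,3-dien-1-yl]benzene, via alkenylalane 20 (not isolated)
Conditions: Me3Al, Cp2ZrCl2 (20 mol %), CH2Cl2, 0 → 23 °C; then I2, THF, −30 °C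
Reagents that add atoms: trimethylaluminium, C[Al](C)C; iodine, II
Why: Negishi carboalumination adds Me–Al syn across the terminal alkyne with aluminium at the terminus, and iodinolysis with retention gives the E iodide.

Step 14
Reactants: 21 [(1E,3E)-4-iodo-3-methylbuta-1,3-dien-1-yl]benzene
Product: 23 tributyl[(1E,3E)-2-methyl-4-phenylbuta-1,3-dien-1-yl]stannane, via dienyllithium 22 (not isolated)
Conditions: t-BuLi (2 equiv), Et2O, −78 °C; then Bu3SnCl
Reagents that add atoms: tributyltin chloride, CCCC[Sn](Cl)(CCCC)CCCC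
Why: Iodine–lithium exchange with retention of alkene geometry, followed by stannylation.

Step 15
Reactants: 15 methyl (2E,4Z,6R,7E,9E)-10-iodo-2,4,6,8-tetramethylundeca-2,4,7,9-tetraenoate; 23 tributyl[(1E,3E)-2-methyl-4-phenylbuta-1,3-dien-1-yl]stannane
Product: 25 methyl (1R,3aR,4R,5S,7aS)-1,3,4,5,7-pentamethyl-5-[(1E,3E)-2-methyl-4-phenylbuta-1,3-dien-1-yl]-3a,4,5,7a-tetrahydro-1H-indene-4-carboxylate, via hexaene 24 (not isolated)
Conditions: Pd2(dba)3 (5 mol %), AsPh3 (20 mol %), CuI (10 mol %), DMF, 23 °C; then 60 °C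
Reagents that add atoms: none
Why: Oxidative addition of the C10–I bond of 15 to zerovalent palladium, tin-to-palladium transfer of the dienyl group of 23 and reductive elimination join C10 to the dienyl CH with retention at both alkenes and give hexaene 24, whose 7,9-diene and 2,3-alkene then combine in a thermal suprafacial [4+2] cycloaddition; the closest known reaction type is the tandem Stille coupling–intramolecular Diels–Alder reaction of polyenoates tethered at the diene terminus. The six-membered ring closes by the [4+2] event itself (bonds C2–C10 and C3–C7 of 24) and the five-membered ring is the annulated tether ring C3–C4=C5–C6–C7, closed by the same C3–C7 bond, its Z-alkene holding the two termini cis and within reach. The two quaternary centres follow from the E geometry of the dienophile and the 9E geometry of the diene (C10 methyl inside, new dienyl arm outside), and the ester-endo transition state places the ester cis to the dienyl arm and makes the ring fusion trans. The diene face is chosen by the single stereocentre C6: 1,3-allylic strain with the C8 methyl keeps the C6–H bond in the diene plane, so the dienophile arrives anti to the C6 methyl. The step needs periselectivity (only the 7,9-diene can reach the dienophile across three atoms), endo over exo selectivity (ester overlap, and a clash of the tether with the C8 methyl in the exo mode), coupling at the vinyl iodide only, and no cyclization of 15 before coupling, which its unconjugated iodine-bearing diene should ensure at 23 °C.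

Step 16
Reactants: 25 methyl (1R,3aR,4R,5S,7aS)-1,3,4,5,7-pentamethyl-5-[(1E,3E)-2-methyl-4-phenylbuta-1,3-dien-1-yl]-3a,4,5,7a-tetrahydro-1H-indene-4-carboxylate
Product: 27 27-nor-zyggomphic acid B [(1R,3aR,4R,5S,7aS)-1,3,4,5,7-pentamethyl-5-[(1E,3E)-2-methyl-4-phenylbuta-1,3-dien-1-yl]-3a,4,5,7a-tetrahydro-1H-indene-4-carboxylic acid], via lithium carboxylate 26 (not isolated)
Conditions: LiSPr, HMPA, 23 °C; then aq. HCl
Reagents that add atoms: none
Why: SN2 demethylation by thiolate at the O-methyl group should cleave the ester without attack at the carbonyl, which is shielded by two adjacent quaternary carbons; acidification gives the acid.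

**Compound list**

1 | methyl (R)-3-hydroxy-2-methylpropanoate | COC(=O)[C@H](C)CO | starting material
2 | methyl (R)-3-[(tert-butyldimethylsilyl)oxy]-2-methylpropanoate | COC(=O)[C@H](C)CO[Si](C)(C)C(C)(C)C | intermediate
3 | (R)-3-[(tert-butyldimethylsilyl)oxy]-2-methylpropanal | O=C[C@H](C)CO[Si](C)(C)C(C)(C)C | intermediate
4 | (2E,4S)-5-[(tert-butyldimethylsilyl)oxy]-2,4-dimethylpent-2-enal (S by a priority change only) | O=C/C(C)=C/[C@H](C)CO[Si](C)(C)C(C)(C)C | intermediate
5 | tert-butyl{[(2S,3E)-6,6-dibromo-2,4-dimethylhexa-3,5-dien-1-yl]oxy}dimethylsilane | BrC(Br)=C/C(C)=C/[C@H](C)CO[Si](C)(C)C(C)(C)C | intermediate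
6 | lithium (3E,5S)-6-[(tert-butyldimethylsilyl)oxy]-3,5-dimethylhex-3-en-1-yn-1-ide | [Li]C#C/C(C)=C/[C@H](C)CO[Si](C)(C)C(C)(C)C | intermediate (not isolated)
7 | tert-butyl{[(2S,3E)-2,4-dimethylhept-3-en-5-yn-1-yl]oxy}dimethylsilane | CC#C/C(C)=C/[C@H](C)CO[Si](C)(C)C(C)(C)C | intermediate
8 | chloro{(2E,4E,6S)-7-[(tert-butyldimethylsilyl)oxy]-4,6-dimethylhepta-2,4-dien-2-yl}bis(cyclopentadienyl)zirconium | C/C(=C\C(C)=C\[C@H](C)CO[Si](C)(C)C(C)(C)C)[Zr](Cl)(C1C=CC=C1)C1C=CC=C1 | intermediate (not isolated)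
9 | tert-butyl{[(2S,3E,5E)-6-iodo-2,4-dimethylhepta-3,5-dien-1-yl]oxy}dimethylsilane | C/C(I)=C\C(C)=C\[C@H](C)CO[Si](C)(C)C(C)(C)C | intermediate
10 | (2S,3E,5E)-6-iodo-2,4-dimethylhepta-3,5-dien-1-ol | C/C(I)=C\C(C)=C\[C@H](C)CO | intermediate
11 | (2S,3E,5E)-6-iodo-2,4-dimethylhepta-3,5-dienal | C/C(I)=C\C(C)=C\[C@H](C)C=O | intermediate
12 | methyl (2Z,4S,5E,7E)-8-iodo-2,4,6-trimethylnona-2,5,7-trienoate | COC(=O)/C(C)=C\[C@@H](C)/C=C(C)/C=C(\C)I | intermediate
13 | (2Z,4S,5E,7E)-8-iodo-2,4,6-trimethylnona-2,5,7-trien-1-ol | OC/C(C)=C\[C@@H](C)/C=C(C)/C=C(\C)I | intermediate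
14 | (2Z,4S,5E,7E)-8-iodo-2,4,6-trimethylnona-2,5,7-trienal | O=C/C(C)=C\[C@@H](C)/C=C(C)/C=C(\C)I | intermediate (not isolated)
15 | methyl (2E,4Z,6R,7E,9E)-10-iodo-2,4,6,8-tetramethylundeca-2,4,7,9-tetraenoate (R by a priority change only) | COC(=O)/C(C)=C/C(C)=C\[C@@H](C)/C=C(C)/C=C(\C)I | intermediate
16 | (E)-4-phenylbut-3-en-2-one | CC(=O)/C=C/c1ccccc1 | starting material
17 | diethyl (3E)-4-phenylbuta-1,3-dien-2-yl phosphate | C=C(OP(=O)(OCC)OCC)/C=C/c1ccccc1 | intermediate (not isolated)
18 | lithium (3E)-4-phenylbut-3-en-1-yn-1-ide | [Li]C#C/C=C/c1ccccc1 | intermediate (not isolated)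
19 | [(1E)-but-1-en-3-yn-1-yl]benzene | C#C/C=C/c1ccccc1 | intermediate
20 | dimethyl[(1E,3E)-2-methyl-4-phenylbuta-1,3-dien-1-yl]alumane | C[Al](C)/C=C(C)/C=C/c1ccccc1 | intermediate (not isolated)
21 | [(1E,3E)-4-iodo-3-methylbuta-1,3-dien-1-yl]benzene | I/C=C(C)/C=C/c1ccccc1 | intermediate
22 | [(1E,3E)-2-methyl-4-phenylbuta-1,3-dien-1-yl]lithium | [Li]/C=C(C)/C=C/c1ccccc1 | intermediate (not isolated)
23 | tributyl[(1E,3E)-2-methyl-4-phenylbuta-1,3-dien-1-yl]stannane | CCCC[Sn](CCCC)(CCCC)/C=C(C)/C=C/c1ccccc1 | intermediate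
24 | methyl (2E,4Z,6S,7E,9E,11E,13E)-2,4,6,8,10,12-hexamethyl-14-phenyltetradeca-2,4,7,9,11,13-hexaenoate (S by a priority change only) | COC(=O)/C(C)=C/C(C)=C\[C@@H](C)/C=C(C)/C=C(C)/C=C(C)/C=C/c1ccccc1 | intermediate (not isolated)
25 | methyl (1R,3aR,4R,5S,7aS)-1,3,4,5,7-pentamethyl-5-[(1E,3E)-2-methyl-4-phenylbuta-1,3-dien-1-yl]-3a,4,5,7a-tetrahydro-1H-indene-4-carboxylate | CC1=C[C@](C)(/C=C(C)/C=C/c2ccccc2)[C@](C)(C(=O)OC)[C@H]2C(C)=C[C@@H](C)[C@H]12 | intermediate
26 | lithium (1R,3aR,4R,5S,7aS)-1,3,4,5,7-pentamethyl-5-[(1E,3E)-2-methyl-4-phenylbuta-1,3-dien-1-yl]-3a,4,5,7a-tetrahydro-1H-indene-4-carboxylate | CC1=C[C@](C)(/C=C(C)/C=C/c2ccccc2)[C@](C)(C(=O)[O-])[C@H]2C(C)=C[C@@H](C)[C@H]12.[Li+] | intermediate (not isolated)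
27 | 27-nor-zyggomphic acid B | CC1=C[C@](C)(/C=C(C)/C=C/c2ccccc2)[C@](C)(C(=O)O)[C@H]2C(C)=C[C@@H](C)[C@H]12 | target

**Step count and risks**

Total step count: 16. Longest linear sequence: 13 steps (steps 1–11, 15, 16).

Steps most likely to fail:

1. Step 15. The cycloaddition may be too slow at temperatures where the Z-dienoate is still safe from a 1,5-hydrogen shift, or endo/exo control may erode; the hindered coupling may also give way to stannane homocoupling. The fallback raises dienophile reactivity by changing its oxidation level. It sets out from 15: reduction with i-Bu2AlH should give the tetraenol F1, and MnO2 the tetraenal F2. Stille coupling of F2 with 23 should give the hexaenal F3, whose more electrophilic enal should cyclize at or below 23 °C (or with Me2AlCl at −78 °C) to the bicyclic aldehyde F4. Pinnick oxidation (NaClO2, NaH2PO4, 2-methylbut-2-ene) of F4 comes back to the route at 27.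

2. Step 6. Zirconium may add at the alkyne carbon next to the alkene, giving the regioisomeric iodide. The fallback fixes the regiochemistry electronically with silicon and sets out from 5. Treatment with n-BuLi (via 6) and then Me3SiCl should give the silyl enyne F5. Hydroalumination with i-Bu2AlH in heptane without donor solvent places aluminium on the silicon-bearing carbon and should give the trans adduct, alkenylalane F6. MeLi then MeI methylates it with retention to the vinylsilane F7, and N-iodosuccinimide in MeCN exchanges silicon for iodine with retention, coming back to the route at 9.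

3. Step 9. The α-stereogenic β,γ-unsaturated aldehyde 11 may enolize (epimerization, alkene migration into conjugation), and Z selectivity may erode. The fallback avoids the aldehyde and sets out from 10. Iodination (I2, PPh3, imidazole) should give the primary iodide F8, and PPh3 in MeCN at 80 °C the phosphonium salt F9. NaN(SiMe3)2 at −78 °C forms the ylide F10, which reacts with 1-[(tert-butyldimethylsilyl)oxy]propan-2-one in a Z-selective Wittig reaction of a non-stabilized ylide with an α-silyloxy ketone to give the silyl ether F11. Bu4NF then comes back to the route at 13.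

Further compounds
F1 | step 15 | (2E,4Z,6R,7E,9E)-10-iodo-2,4,6,8-tetramethylundeca-2,4,7,9-tetraen-1-ol | OC/C(C)=C/C(C)=C\[C@@H](C)/C=C(C)/C=C(\C)I
F2 | step 15 | (2E,4Z,6R,7E,9E)-10-iodo-2,4,6,8-tetramethylundeca-2,4,7,9-tetraenal | O=C/C(C)=C/C(C)=C\[C@@H](C)/C=C(C)/C=C(\C)I
F3 | step 15 | (2E,4Z,6S,7E,9E,11E,13E)-2,4,6,8,10,12-hexamethyl-14-phenyltetradeca-2,4,7,9,11,13-hexaenal | O=C/C(C)=C/C(C)=C\[C@@H](C)/C=C(C)/C=C(C)/C=C(C)/C=C/c1ccccc1
F4 | step 15 | (1R,3aR,4R,5S,7aS)-1,3,4,5,7-pentamethyl-5-[(1E,3E)-2-methyl-4-phenylbuta-1,3-dien-1-yl]-3a,4,5,7a-tetrahydro-1H-indene-4-carbaldehyde | CC1=C[C@](C)(/C=C(C)/C=C/c2ccccc2)[C@](C)(C=O)[C@H]2C(C)=C[C@@H](C)[C@H]12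
F5 | step 6 | tert-butyl{[(2S,3E)-2,4-dimethyl-6-(trimethylsilyl)hex-3-en-5-yn-1-yl]oxy}dimethylsilane | C[Si](C)(C)C#C/C(C)=C/[C@H](C)CO[Si](C)(C)C(C)(C)C
F6 | step 6 | diisobutyl{(1E,3E,5S)-6-[(tert-butyldimethylsilyl)oxy]-3,5-dimethyl-1-(trimethylsilyl)hexa-1,3-dien-1-yl}alumane | C[Si](C)(C)/C(=C/C(C)=C/[C@H](C)CO[Si](C)(C)C(C)(C)C)[Al](CC(C)C)CC(C)C
F7 | step 6 | tert-butyl{[(2S,3E,5E)-2,4-dimethyl-6-(trimethylsilyl)hepta-3,5-dien-1-yl]oxy}dimethylsilane | C/C(=C\C(C)=C\[C@H](C)CO[Si](C)(C)C(C)(C)C)[Si](C)(C)C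
F8 | step 9 | (2E,4E,6S)-2,7-diiodo-4,6-dimethylhepta-2,4-diene | C/C(I)=C\C(C)=C\[C@H](C)CI
F9 | step 9 | [(2S,3E,5E)-6-iodo-2,4-dimethylhepta-3,5-dien-1-yl]triphenylphosphonium iodide | C/C(I)=C\C(C)=C\[C@H](C)C[P+](c1ccccc1)(c1ccccc1)c1ccccc1.[I-]
F10 | step 9 | [(2S,3E,5E)-6-iodo-2,4-dimethylhepta-3,5-dien-1-ylidene]triphenylphosphorane | C/C(I)=C\C(C)=C\[C@H](C)C=P(c1ccccc1)(c1ccccc1)c1ccccc1
F11 | step 9 | tert-butyl{[(2Z,4S,5E,7E)-8-iodo-2,4,6-trimethylnona-2,5,7-trien-1-yl]oxy}dimethylsilane | CC(C)(C)[Si](C)(C)OC/C(C)=C\[C@@H](C)/C=C(C)/C=C(\C)I
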